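**Retrosynthetic overview**

- The carbinol carbon lies between the exo-methylene carbon of the 1,1-disubstituted alkene and an unbranched CH2–CH2 tether to C5 of the oxane ring. Cutting the bond from the carbinol carbon to that CH2 gives a non-enolisable 2-alkylacrolein (18) and a primary alkylzinc, joined by a catalytic enantioselective 1,2-addition that also sets the (R)-carbinol.
- The acrylic acid is carried through the coupling at a lower level, as the zinc-inert CH2CO2Me group, and restored afterwards by reduction to the aldehyde, α-methylenation and oxidation.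
- The oxane, the only ring, is formed before the key step: as a lactol after ozonolysis (step 4), then fixed by Wittig olefination and reversible oxa-Michael closure (step 5). C5 is set by an Evans alkylation and relays C2 to the 2,5-trans diequatorial arrangement.
- The enal comes in two steps from geranyl bromide and methallyl alcohol (dianion alkylation, MnO2).

Key step: step 9

Remark: the facial sense of the titanium bis(sulfonamide) catalyst is assigned by analogy with aromatic and other α,β-unsaturated aldehydes; bis(trimethylsilylmethyl)zinc is taken as a stock reagent (from commercial Me3SiCH2MgCl and ZnCl2) that contributes no atoms to the product.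

**Route**

Step 1
Reactants: 1 (4S)-4-benzyl-1,3-oxazolidin-2-one; 2 hex-5-enoyl chloride
Product: 3 (4S)-4-benzyl-3-(hex-5-enoyl)-1,3-oxazolidin-2-one
Conditions: Et3N, DMAP (cat.), CH2Cl2, 0 °C → rt
Reagents that add atoms: none
Why: DMAP-catalysed N-acylation of the oxazolidinone by the acid chloride installs the chiral auxiliary that will control ring carbon C5; no stereocentre is formed.

Step 2
Reactants: 3 (4S)-4-benzyl-3-(hex-5-enoyl)-1,3-oxazolidin-2-one; 4 tert-butyl bromoacetate
Product: 6 tert-butyl (3R)-3-{[(4S)-4-benzyl-2-oxo-1,3-oxazolidin-3-yl]carbonyl}hept-6-enoate, via sodium enolate 5 (not isolated)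
Conditions: NaHMDS, THF, −78 °C; then 4, −78 → −30 °C
Reagents that add atoms: none
Why: Evans asymmetric alkylation, in which the chelated (Z)-sodium enolate is alkylated on the face opposite the benzyl group, sets the future ring C5 stereocentre (3R in 6).

Step 3
Reactants: 6 tert-butyl (3R)-3-{[(4S)-4-benzyl-2-oxo-1,3-oxazolidin-3-yl]carbonyl}hept-6-enoate
Product: 7 (2R)-2-(but-3-en-1-yl)butane-1,4-diol
Conditions: LiAlH4, THF, 0 °C → rt; aqueous NaOH work-up
Reagents that add atoms: none
Why: Hydride reduction cleaves the imide to the primary alcohol and reduces the tert-butyl ester in the same operation, releasing the auxiliary for recovery and leaving the stereocentre untouched.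

Step 4
Reactants: 7 (2R)-2-(but-3-en-1-yl)butane-1,4-diol
Product: 9 (5R)-5-(2-hydroxyethyl)oxan-2-ol (anomeric mixture), via ozonide 8 (not isolated)
Conditions: O3, CH2Cl2, −78 °C; then PPh3, −78 °C → rt
Reagents that add atoms: ozone, [O-][O+]=O
Why: Ozonolysis with reductive work-up cleaves the only alkene to the aldehyde, which closes with the hydroxymethyl group to the six-membered lactol; the anomeric centre is of no consequence.

Step 5
Reactants: 9 (5R)-5-(2-hydroxyethyl)oxan-2-ol; 10 methyl (triphenyl-λ5-phosphanylidene)acetate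
Product: 12 methyl 2-[(2R,5R)-5-(2-hydroxyethyl)oxan-2-yl]acetate, via hydroxy enoate 11 (not isolated)
Conditions: toluene, 80 °C; then KOt-Bu (0.2 equiv), THF, 0 °C → rt
Reagents that add atoms: none
Why: Wittig olefination of the open-chain aldehyde of the lactol gives the (E)-enoate, and base-mediated reversible 6-exo-trig oxa-Michael addition of the hydroxymethyl oxygen closes the oxane under thermodynamic control, so that C5 relays C2 to the 2,5-trans diequatorial isomer (the seven-membered alternative from the hydroxyethyl group is disfavoured).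

Step 6
Reactants: 12 methyl 2-[(2R,5R)-5-(2-hydroxyethyl)oxan-2-yl]acetate
Product: 13 methyl 2-[(2R,5R)-5-(2-iodoethyl)oxan-2-yl]acetate
Conditions: I2, PPh3, imidazole, CH2Cl2, 0 °C → rt
Reagents that add atoms: iodine, II
Why: Appel-type iodination converts the primary alcohol into the primary iodide by SN2 displacement of the alkoxyphosphonium ion, with no stereocentre involved.

Step 7
Reactants: 14 geranyl bromide [(2E)-1-bromo-3,7-dimethylocta-2,6-diene]; 15 2-methylprop-2-en-1-ol
Product: 17 (5E)-6,10-dimethyl-2-methylideneundeca-5,9-dien-1-ol, via dilithio alkoxide 16 (not isolated)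
Conditions: 15, n-BuLi (2.1 equiv), TMEDA, Et2O, 0 °C → rt; then 14, −78 °C → rt
Reagents that add atoms: none
Why: Double deprotonation of methallyl alcohol gives a dianion whose two allylic termini are equivalent, and its SN2 alkylation at the primary carbon of geranyl bromide should give the 2-substituted allylic alcohol with the (E)-olefin retained.

Step 8
Reactants: 17 (5E)-6,10-dimethyl-2-methylideneundeca-5,9-dien-1-ol
Product: 18 (5E)-6,10-dimethyl-2-methylideneundeca-5,9-dienal
Conditions: activated MnO2, CH2Cl2, rt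
Reagents that add atoms: none
Why: Allylic oxidation with MnO2 is selective for the allylic alcohol and stops at the aldehyde, giving the 2-alkylacrolein, which is used without storage.

Step 9
Reactants: 13 methyl 2-[(2R,5R)-5-(2-iodoethyl)oxan-2-yl]acetate; 18 (5E)-6,10-dimethyl-2-methylideneundeca-5,9-dienal
Product: 21 methyl 2-[(2R,5S)-5-[(3R,7E)-3-hydroxy-8,12-dimethyl-4-methylidenetrideca-7,11-dien-1-yl]oxan-2-yl]acetate, via bis-alkylzinc 19 (not isolated), via silylmethyl alkylzinc 20 (not isolated)
Conditions: (i) Et2Zn (neat, excess), CuI (0.3 mol%), 50 °C, then vacuum; (ii) (Me3SiCH2)2Zn, Et2O, rt; (iii) Ti(Oi-Pr)4 (2 equiv), (1S,2S)-1,2-bis(trifluoromethanesulfonamido)cyclohexane (8 mol%), toluene, −20 °C; then 18, −20 °C; aq. NH4Cl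
Reagents that add atoms: none
Why: Iodine–zinc exchange turns the primary iodide into the ester-bearing dialkylzinc 19, which redistributes with (Me3SiCH2)2Zn to the mixed reagent 20 whose silylmethyl group is not transferred; the chiral titanium bis(sulfonamide) complex formed from Ti(Oi-Pr)4 and the (1S,2S)-ligand then activates the aldehyde of 18 and mediates ligand-accelerated 1,2-transfer of the alkyl group from zinc to the carbonyl carbon. The closest known reaction type is the Ti(Oi-Pr)4/trans-1,2-bis(trifluoromethanesulfonamido)cyclohexane-catalysed addition of functionalised dialkylzincs (ester, nitrile or halide in the chain) to aldehydes, in which α-branched α,β-unsaturated aldehydes are among the best substrates. No ring is closed in this step. The single new stereocentre, the carbinol carbon, is set by the catalyst alone: the (1R,2R)-ligand is known to direct alkyl groups to the Si face of aromatic and α,β-unsaturated aldehydes, so the (1S,2S)-ligand should give Re-face attack, which with OH > C(=CH2) > CH2 corresponds to (R); the ring stereocentres lie three and six bonds away and should not interfere. The step needs 1,2- rather than 1,4-addition, attack on the aldehyde rather than the ester, and one enantiotopic face: the titanium-bound aldehyde is far more electrophilic than the methyl ester, which dialkylzincs do not touch, uncatalysed conjugate addition of dialkylzincs to enals is slow, and the 2-alkyl group of the acrolein (no β-substituent, so no E/Z issue) gives the two carbonyl substituents, H and the branched alkenyl group, the size difference on which the catalyst discriminates.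

Step 10
Reactants: 21 methyl 2-[(2R,5S)-5-[(3R,7E)-3-hydroxy-8,12-dimethyl-4-methylidenetrideca-7,11-dien-1-yl]oxan-2-yl]acetate
Product: 22 2-[(2R,5S)-5-[(3R,7E)-3-hydroxy-8,12-dimethyl-4-methylidenetrideca-7,11-dien-1-yl]oxan-2-yl]acetaldehyde
Conditions: DIBAL-H (2.2 equiv), CH2Cl2, −78 °C; MeOH, aq. Rochelle salt
Reagents that add atoms: none
Why: Partial reduction of the methyl ester by DIBAL-H at low temperature should stop at the aldehyde because the tetrahedral aluminium hemiacetal, chelated by the ring oxygen, survives until the quench, while the free hydroxyl is merely deprotonated.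

Step 11
Reactants: 22 2-[(2R,5S)-5-[(3R,7E)-3-hydroxy-8,12-dimethyl-4-methylidenetrideca-7,11-dien-1-yl]oxan-2-yl]acetaldehyde
Product: 23 2-[(2R,5S)-5-[(3R,7E)-3-hydroxy-8,12-dimethyl-4-methylidenetrideca-7,11-dien-1-yl]oxan-2-yl]prop-2-enal
Conditions: aq. HCHO (37%), pyrrolidine (10 mol%), propionic acid (10 mol%), i-PrOH, 45 °C
Reagents that add atoms: formaldehyde, C=O
Why: Organocatalytic α-methylenation (enamine Mannich reaction with formaldehyde, then elimination of the amine) converts the CH2CHO group into the 2-substituted acrolein, and any reversible oxa-Michael opening of the ring re-closes to the more stable 2,5-trans isomer, so C2 stays under the control of C5.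

Step 12
Reactants: 23 2-[(2R,5S)-5-[(3R,7E)-3-hydroxy-8,12-dimethyl-4-methylidenetrideca-7,11-dien-1-yl]oxan-2-yl]prop-2-enal
Product: 24 2-[(2R,5S)-5-[(3R,7E)-3-hydroxy-8,12-dimethyl-4-methylidenetrideca-7,11-dien-1-yl]oxan-2-yl]prop-2-enoic acid
Conditions: NaClO2, NaH2PO4, 2-methylbut-2-ene, t-BuOH/H2O, rt
Reagents that add atoms: sodium chlorite, [Na+].[O-]Cl=O
Why: Pinnick oxidation converts the enal chemoselectively into the acrylic acid, with 2-methylbut-2-ene scavenging hypochlorous acid so that the trisubstituted alkenes and the allylic alcohol are left untouched.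

**Compound list**

1 | (4S)-4-benzyl-1,3-oxazolidin-2-one | O=C1N[C@@H](Cc2ccccc2)CO1 | starting material
2 | hex-5-enoyl chloride | C=CCCCC(=O)Cl | starting material
3 | (4S)-4-benzyl-3-(hex-5-enoyl)-1,3-oxazolidin-2-one | C=CCCCC(=O)N1[C@@H](Cc2ccccc2)COC1=O | intermediate
4 | tert-butyl bromoacetate | CC(C)(C)OC(=O)CBr | starting material
5 | sodium (Z)-enolate of 3 | C=CCC/C=C(\[O-])N1[C@@H](Cc2ccccc2)COC1=O.[Na+] | intermediate (not isolated)
6 | tert-butyl (3R)-3-{[(4S)-4-benzyl-2-oxo-1,3-oxazolidin-3-yl]carbonyl}hept-6-enoate | CC(C)(C)OC(=O)C[C@H](C(=O)N1[C@@H](Cc2ccccc2)COC1=O)CCC=C | intermediate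
7 | (2R)-2-(but-3-en-1-yl)butane-1,4-diol | OCC[C@H](CO)CCC=C | intermediate
8 | 3-[(3R)-5-hydroxy-3-(hydroxymethyl)pentyl]-1,2,4-trioxolane (ozonide) | OCC[C@H](CO)CCC1OCOO1 | intermediate (not isolated)
9 | (5R)-5-(2-hydroxyethyl)oxan-2-ol (anomeric mixture) | OCC[C@H]1CCC(O)OC1 | intermediate
10 | methyl (triphenyl-λ5-phosphanylidene)acetate | COC(=O)C=P(c1ccccc1)(c1ccccc1)c1ccccc1 | starting material
11 | methyl (2E,6R)-7-hydroxy-6-(2-hydroxyethyl)hept-2-enoate | OCC[C@H](CO)CC/C=C/C(=O)OC | intermediate (not isolated)
12 | methyl 2-[(2R,5R)-5-(2-hydroxyethyl)oxan-2-yl]acetate | OCC[C@H]1CC[C@H](CC(=O)OC)OC1 | intermediate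
13 | methyl 2-[(2R,5R)-5-(2-iodoethyl)oxan-2-yl]acetate | ICC[C@H]1CC[C@H](CC(=O)OC)OC1 | intermediate
14 | geranyl bromide, (2E)-1-bromo-3,7-dimethylocta-2,6-diene | BrC/C=C(\C)CCC=C(C)C | starting material
15 | 2-methylprop-2-en-1-ol | C=C(C)CO | starting material
16 | dilithio derivative of 15 (lithium 2-(lithiomethyl)prop-2-en-1-olate) | [Li]CC(=C)CO[Li] | intermediate (not isolated)
17 | (5E)-6,10-dimethyl-2-methylideneundeca-5,9-dien-1-ol | C=C(CO)CC/C=C(\C)CCC=C(C)C | intermediate
18 | (5E)-6,10-dimethyl-2-methylideneundeca-5,9-dienal | C=C(C=O)CC/C=C(\C)CCC=C(C)C | intermediate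
19 | bis{2-[(3R,6R)-6-(2-methoxy-2-oxoethyl)oxan-3-yl]ethyl}zinc | [Zn](CC[C@H]1CC[C@H](CC(=O)OC)OC1)CC[C@H]1CC[C@H](CC(=O)OC)OC1 | intermediate (not isolated)
20 | {2-[(3R,6R)-6-(2-methoxy-2-oxoethyl)oxan-3-yl]ethyl}[(trimethylsilyl)methyl]zinc | C[Si](C)(C)C[Zn]CC[C@H]1CC[C@H](CC(=O)OC)OC1 | intermediate (not isolated)
21 | methyl 2-[(2R,5S)-5-[(3R,7E)-3-hydroxy-8,12-dimethyl-4-methylidenetrideca-7,11-dien-1-yl]oxan-2-yl]acetate | C=C(CC/C=C(\C)CCC=C(C)C)[C@H](O)CC[C@H]1CC[C@H](CC(=O)OC)OC1 | intermediate
22 | 2-[(2R,5S)-5-[(3R,7E)-3-hydroxy-8,12-dimethyl-4-methylidenetrideca-7,11-dien-1-yl]oxan-2-yl]acetaldehyde | C=C(CC/C=C(\C)CCC=C(C)C)[C@H](O)CC[C@H]1CC[C@H](CC=O)OC1 | intermediate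
23 | 2-[(2R,5S)-5-[(3R,7E)-3-hydroxy-8,12-dimethyl-4-methylidenetrideca-7,11-dien-1-yl]oxan-2-yl]prop-2-enal | C=C(CC/C=C(\C)CCC=C(C)C)[C@H](O)CC[C@H]1CC[C@H](C(=C)C=O)OC1 | intermediate
24 | 2-[(2R,5S)-5-[(3R,7E)-3-hydroxy-8,12-dimethyl-4-methylidenetrideca-7,11-dien-1-yl]oxan-2-yl]prop-2-enoic acid | C=C(CC/C=C(\C)CCC=C(C)C)[C@H](O)CC[C@H]1CC[C@H](C(=C)C(=O)O)OC1 | target

**Step count and risks**

Total step count: 12. Longest linear sequence: 10 steps (steps 1–6 and 9–12); the enal branch (steps 7–8) joins at step 9.

Steps most likely to fail: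

1. Step 9. The iodine–zinc exchange may be incomplete, the catalyst may discriminate poorly between the faces of a 2-alkylacrolein that has no β-substituent, and isopropoxide-mediated Meerwein–Ponndorf–Verley reduction of the enal may compete. The fallback sets out from 13 and 18. A cobalt-catalysed chromium(II)-mediated Nozaki–Hiyama–Kishi-type alkylation (CrCl2, cobalt phthalocyanine cat., DMF, rt) should join the same bond without stereocontrol and give methyl 2-[(2R,5S)-5-[(7E)-3-hydroxy-8,12-dimethyl-4-methylidenetrideca-7,11-dien-1-yl]oxan-2-yl]acetate as a mixture of carbinol epimers F1. Oxidation with Dess–Martin periodinane should give the enone methyl 2-[(2R,5R)-5-[(7E)-8,12-dimethyl-4-methylidene-3-oxotrideca-7,11-dien-1-yl]oxan-2-yl]acetate F2. Corey–Bakshi–Shibata reduction with the (S)-methyl oxazaborolidine and catecholborane at −78 °C, the branched alkenyl group acting as the large substituent, should then set the (R)-carbinol under reagent control and return to the route at 21.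

2. Step 11. The enamine of the β-alkoxy aldehyde may expel the ring oxygen (retro-oxa-Michael ring opening), leading to erosion at C2 or decomposition, and the acrolein product may oligomerise. The fallback sets out from 21 and stays at the ester level. Excess LDA (THF, −78 °C) should give the dilithio ester enolate/alkoxide F3, which is trapped with Eschenmoser's salt to give the Mannich base methyl 3-(dimethylamino)-2-[(2R,5S)-5-[(3R,7E)-3-hydroxy-8,12-dimethyl-4-methylidenetrideca-7,11-dien-1-yl]oxan-2-yl]propanoate F4. Methyl iodide should convert it into the trimethylammonium iodide F5, and DBU should eliminate trimethylamine to give the acrylate methyl 2-[(2R,5S)-5-[(3R,7E)-3-hydroxy-8,12-dimethyl-4-methylidenetrideca-7,11-dien-1-yl]oxan-2-yl]prop-2-enoate F6. Saponification with LiOH in THF/water comes back to the route at the target 24.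

3. Step 5. Equilibration of the simple ester oxa-Michael adduct may be too slow to reach the trans isomer cleanly, and closure by the hydroxyethyl oxygen may compete. The fallback sets out from 9 and uses a doubly activated acceptor so that ring closure is freely reversible. Knoevenagel condensation with dimethyl malonate (piperidinium acetate, or TiCl4/pyridine) should give the alkylidene malonate dimethyl 2-[(4R)-5-hydroxy-4-(2-hydroxyethyl)pentylidene]propanedioate F7, which cyclises in the same flask to dimethyl 2-[(2R,5R)-5-(2-hydroxyethyl)oxan-2-yl]propanedioate F8. Krapcho demethoxycarbonylation (LiCl, wet DMSO, 150 °C) comes back to the route at 12.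

Further compounds
F1 | step 9 | methyl 2-[(2R,5S)-5-[(7E)-3-hydroxy-8,12-dimethyl-4-methylidenetrideca-7,11-dien-1-yl]oxan-2-yl]acetate, mixture of carbinol epimers | C=C(CC/C=C(\C)CCC=C(C)C)C(O)CC[C@H]1CC[C@H](CC(=O)OC)OC1
F2 | step 9 | methyl 2-[(2R,5R)-5-[(7E)-8,12-dimethyl-4-methylidene-3-oxotrideca-7,11-dien-1-yl]oxan-2-yl]acetate | C=C(CC/C=C(\C)CCC=C(C)C)C(=O)CC[C@H]1CC[C@H](CC(=O)OC)OC1
F3 | step 11 | dilithio ester enolate/alkoxide of 21 | C=C(CC/C=C(\C)CCC=C(C)C)[C@H](O[Li])CC[C@H]1CC[C@H](C=C(OC)O[Li])OC1
F4 | step 11 | methyl 3-(dimethylamino)-2-[(2R,5S)-5-[(3R,7E)-3-hydroxy-8,12-dimethyl-4-methylidenetrideca-7,11-dien-1-yl]oxan-2-yl]propanoate, mixture of epimers at the ester α-carbon | C=C(CC/C=C(\C)CCC=C(C)C)[C@H](O)CC[C@H]1CC[C@H](C(CN(C)C)C(=O)OC)OC1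
F5 | step 11 | trimethylammonium iodide derived from F4 | C=C(CC/C=C(\C)CCC=C(C)C)[C@H](O)CC[C@H]1CC[C@H](C(C[N+](C)(C)C)C(=O)OC)OC1.[I-]
F6 | step 11 | methyl 2-[(2R,5S)-5-[(3R,7E)-3-hydroxy-8,12-dimethyl-4-methylidenetrideca-7,11-dien-1-yl]oxan-2-yl]prop-2-enoate | C=C(CC/C=C(\C)CCC=C(C)C)[C@H](O)CC[C@H]1CC[C@H](C(=C)C(=O)OC)OC1
F7 | step 5 | dimethyl 2-[(4R)-5-hydroxy-4-(2-hydroxyethyl)pentylidene]propanedioate | OCC[C@H](CO)CCC=C(C(=O)OC)C(=O)OC
F8 | step 5 | dimethyl 2-[(2R,5R)-5-(2-hydroxyethyl)oxan-2-yl]propanedioate | OCC[C@H]1CC[C@H](C(C(=O)OC)C(=O)OC)OC1
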